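Ring positions carry the locants of the target throughout: O1, C2 (bearing the carbinol carbon C1' with ring B), C3 (bearing ring A), C4 (bearing oxygen), C5 (CH2).

## Analysis of the target

The target is a single oxolane ring with substituents on three adjacent carbons: C2 carries the secondary carbinol C1' that bears ring B, C3 carries ring A directly, C4 carries a hydroxyl, and C5 is an unsubstituted CH2. Rings A and B are both 4-hydroxy-3-methoxyphenyl groups. There are four contiguous stereocentres, C1' (R), C2 (S), C3 (R) and C4 (S). The three ring substituents lie on one face of the oxolane (2,3-cis and 3,4-cis), and C1' is an exocyclic centre next to C2. The sensitive functions are the two free phenols, the benzylic C1' alcohol para to a phenol (prone to ionisation, quinone methide formation and hydrogenolysis), and the C4 oxygen, whose loss from any C2=C3 unsaturated intermediate leads to a furan. The main difficulty is the all-cis array: it is the most crowded arrangement of the ring, so it must be made under kinetic control and in register with C1'. The strategy rests on O1 and ring A sitting on the adjacent carbons C2 and C3. An O1–C2=C3–aryl enol ether is the direct precursor of the cis C2–H/C3–H pair, and it arises when the C5 oxygen and an aryl group add across a C2≡C3 alkyne that already carries C1' at one end and C4 at the other.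

## Retrosynthetic reasoning

**17 back to 16 and 15.** The last two operations only remove protecting groups. The phenols travel as benzyl ethers, which are inert to organozinc reagents, carbonate with palladium, fluoride and homogeneous hydrogenation, and are released from 16 by hydrogenolysis. The C4 oxygen travels as a triisopropylsilyl ether and is released from 15. The free phenols and the para-hydroxybenzylic alcohol therefore exist only in the final product.

**15 back to 14.** The C2–H and C3–H bonds are cut together. Both hydrogens lie on the face opposite the C4 oxygen, so they correspond to one syn addition to the C2=C3 enol ether of 14, and the forward reaction has to select that face. In 14, C1' and ring A are cis on the double bond, so allylic 1,3-strain places the C1'–H bond in the alkene plane. With the R configuration at C1', the C1' oxygen then points to the face opposite the C4 silyl ether and ring B to the same face as it. A free C1' hydroxyl can therefore deliver the metal to exactly the face that must be reduced, while the C4 silyl ether and ring B shield the other face. A silyl ether at C1' would sit on the face to be reduced, which is why the C1' oxygen is unmasked before the hydrogenation. The C4 oxygen must stay silylated: a free C4 hydroxyl would direct the metal to the wrong face and would lose water easily to give a furan.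

**14 back to 13.** Only the C1' silyl group is removed. The two silyl ethers of 13 are chosen to differ widely in lability (triethylsilyl at C1', triisopropylsilyl at C4).

**13 back to 10 and 12.** This is the key disconnection: the O1–C2 and C3–aryl bonds are cut. Both belong to the enol ether, and undoing them leaves the C2≡C3 alkyne of 10, with the C5 hydroxyl placed for a 5-endo closure, and the ring A iodide 12. The cut removes the ring and ring A in one operation. It leaves a linear precursor whose two stereocentres (C4 and C1') are separated by the alkyne and can be set independently. The forward reaction must add oxygen to C2 and aryl to C3 across the alkyne in an anti sense, which is what attack of the hydroxyl on an alkyne activated by an arylpalladium species, followed by reductive elimination, would do.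

**10 back to 9 and 8.** These are protecting-group adjustments. The C5 hydroxyl is released from the pivalate 9, and the C1' hydroxyl of 8 is silylated beforehand. The C1' oxygen is protected in the key step because a free propargylic hydroxyl could bind palladium, favour insertion of the alkyne into the aryl–palladium bond, and be oxidised.

**8 back to 5 and 6 (through 7).** The C1'–C2 bond is cut between the alkynyl nucleophile 7, made from alkyne 5, and the commercial aromatic aldehyde 6. This is the most convergent cut of the chain, and the C1' centre is set by a catalyst-controlled addition to an aromatic aldehyde. It is preferred to setting C1' by reduction of a carbonyl group flanked by the aryl and alkynyl groups, because catalytic reductions distinguish two such π-substituents poorly.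

**5 back to 4, 3, 2 and 1.** C4 and C5 come from the chiral pool. Aldehyde 1 supplies the C4 stereocentre and C5; one-carbon homologation to 2 turns the aldehyde carbon into C3 and adds C2. The acetonide is removed at the stage of 2, before any acid-sensitive benzylic carbinol exists. The primary hydroxyl of 3 is then masked as the pivalate 4 and the secondary one as the silyl ether 5.

**12 back to 11.** The O–benzyl bond of the ring A iodide is cut; 11 is commercial.

## Alternatives that were turned down

**Alternative 1:** oxidative ring expansion of a furyl carbinol to a pyranone used as a temporary six-membered template.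
- Disconnection: the C1' oxygen is tied to C5 and C2–C5 are read as a furan.
- Forward key step: the carbinol A2 (ring B as benzyl ether) is oxidised at the anode in methanol with a bromide mediator, and mild acid then rearranges the product to the hydroxypyranone A1 (Achmatowicz rearrangement). A1 has C2 as a ketone, C3=C4 as an enone and C5 as a hemiacetal.
- For it: A2 is two or three steps from 6 and a 2-furyl nucleophile, and its one stereocentre comes from a routine asymmetric ketone reduction. The rearrangement is well established for this substrate class. Electricity replaces a stoichiometric oxidant that could attack the electron-rich ring B. On precedent and on ease of reaching the key substrate this route is stronger than the chosen one.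
- Against it: A1 contains neither ring A nor any ring stereocentre.
  - Ring A must go onto the α-carbon of the enone (C3), an oxygen onto the β-carbon (C4), and the C2 ketone and the C5 hemiacetal must be reduced.
  - The ring oxygen must then be moved. In A1 it is the C1' oxygen, in the target it is the C2 oxygen, so the pyran must be opened and an oxolane closed from the C2 oxygen to C5.
  - The three all-cis centres are set one at a time on a ring that is later destroyed.
  - C1' in A1 is benzylic and α to a ketone, so it can epimerise in the acid step and in the enone chemistry.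
- Comparison: at least eight to ten operations would follow A1, against four after 13. The chosen strategy gives up precedent but puts O1 and ring A in their final positions in one step and reduces the ring stereochemistry to one hydrogenation.

**Alternative 2:** conjunctive cross-coupling across a Z-alkenyl boronate.
- Disconnection: C3–aryl and C4–C5 are cut; no ring is formed.
- Forward key step: the boron ate complex from the Z-alkenyl pinacol boronate A4 and the silylmethyl Grignard reagent A6 reacts with the ring A triflate A5 under Pd(OAc)2 with a chiral ferrocenyl bisphosphine. A4 already holds C1' and C2, with the C2 oxygen as a 4-methoxybenzyl ether and the C1' oxygen as a silyl ether. The arylpalladium species activates the alkene, the silylmethyl group migrates from boron to C4, and reductive elimination forms C3–aryl. The product A3 has boron on C4 and the silylmethyl group as C5.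
- For it: two C–C bonds and two stereocentres (C3 and C4) form in one catalytic, stereospecific, three-component step. The C–B and C–Si bonds can both be oxidised with retention in one operation. There is no acid-labile enol ether and no late hydrogenation whose face must be controlled. On explicit control of C3 and C4 it is stronger than the chosen route.
- Against it:
  - A4 needs the C1'/C2 diol pair with differentiated protecting groups and a Z-alkenyl boronate. Its synthesis is at least as long as that of 10 and must set C2, which the chosen route obtains from the hydrogenation.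
  - The coupling is best behaved with unsubstituted vinyl boron ate complexes. A4 is β-substituted, branched and oxygenated at the allylic carbon, so direct alkenyl transfer (the Suzuki–Miyaura pathway) competes.
  - β-Alkoxide and β-hydride elimination from the C3–palladium intermediate also compete, because C2–O and C2–H are both β to it.
  - The catalyst must override the adjacent C2 centre.
  - After A3 there remain the oxidation, selective activation of the primary C5 hydroxyl, oxidative removal of the 4-methoxybenzyl group next to an equally electron-rich benzylic ether on ring B, ring closure and two deprotections.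
- Comparison: the sequence is longer and spreads risk over several steps. The chosen route concentrates the risk in one step and closes the ring in that step.

**Alternative 3:** [3+2] annulation of an allylsilane with an aldehyde.
- Disconnection: C2–C3 and O1–C5 are cut.
- Forward key step: a Lewis acid activates the α-silyloxy aldehyde A8 (C1' centre, ring B). The E-allylsilane A9 (ring A as pivalate) attacks with its aryl-bearing carbon to form C2–C3. Silicon bridges the resulting β-silyl cation, and the aldehyde oxygen closes onto C5 as silicon shifts to C4, which gives the oxolane A7.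
- For it: it is the most convergent of the routes. The ring, two bonds and three stereocentres form in one step from two short fragments, and the 2,3-cis relationship is the one needed. On bonds and stereocentres per step it is stronger than the chosen key step, which creates no stereocentre, and the annulation is a known reaction class.
- Against it:
  - Stereospecific addition across the E alkene puts silicon on C4 trans to ring A. Oxidation of the C–Si bond is stereoretentive, so the C4 oxygen would end trans to ring A, while the target is 3,4-cis. An inversion at a hindered secondary centre next to an aryl group would still be needed.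
  - Oxidation of a dimethyl(phenyl)silyl group starts with electrophilic removal of the phenyl group. Such electrophiles also threaten the electron-rich ring B and its benzylic silyl ether; the pivalate deactivates only ring A.
  - The stereocentre of A8 is benzylic and enolisable, so it racemises easily, and the C1'/C2 relationship depends on Felkin-type control by this centre.
  - The aryl-conjugated allylsilane A9 is a weak nucleophile, and simple allyl transfer with loss of silicon competes.
- Comparison: in the chosen route C4 comes unambiguously from the chiral pool and the all-cis arrangement follows from one-face hydrogenation. The price is a key step without direct precedent.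

Key step: step 9

Assumptions on the chemistry: aldehyde 1 oligomerises on storage and is used freshly distilled; alkyne 2 is volatile and is carried forward as a concentrated solution.

## Route

Step 1
Reactants: 1 (R)-2,2-dimethyl-1,3-dioxolane-4-carbaldehyde
Product: 2 (S)-4-ethynyl-2,2-dimethyl-1,3-dioxolane
Conditions: dimethyl (1-diazo-2-oxopropyl)phosphonate, K2CO3, MeOH, 0 °C to rt
Reagents that add atoms: dimethyl (1-diazo-2-oxopropyl)phosphonate, COP(=O)(OC)C(=[N+]=[N-])C(C)=O
Why: Ohira–Bestmann variant of the Seyferth–Gilbert homologation: methanolysis of the acetyl group frees the diazomethylphosphonate anion, which converts the aldehyde into the terminal alkyne through a vinylidene carbene and 1,2-hydrogen shift. The mild carbonate conditions leave the α-alkoxy stereocentre (the future C4) untouched; its descriptor changes from R to S only because the substituent priorities change.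

Step 2
Reactants: 2 (S)-4-ethynyl-2,2-dimethyl-1,3-dioxolane
Product: 3 (S)-but-3-yne-1,2-diol
Conditions: Amberlyst 15 (H+ form), MeOH, rt; filter, concentrate
Reagents that add atoms: none
Why: Acid-catalysed transketalisation to methanol releases the 1,2-diol. It is done here because nothing acid-sensitive is present yet, and filtration of the resin avoids an aqueous work-up of the water-soluble diol.

Step 3
Reactants: 3 (S)-but-3-yne-1,2-diol
Product: 4 (2S)-2-hydroxybut-3-yn-1-yl 2,2-dimethylpropanoate
Conditions: PivCl (1.05 equiv), pyridine, CH2Cl2, −20 to 0 °C
Reagents that add atoms: pivaloyl chloride, CC(C)(C)C(=O)Cl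
Why: Acylation with the bulky acid chloride at low temperature selects the primary over the secondary propargylic hydroxyl. The pivalate survives organozinc and silylation chemistry and is later removed reductively without touching silyl ethers.

Step 4
Reactants: 4 (2S)-2-hydroxybut-3-yn-1-yl 2,2-dimethylpropanoate
Product: 5 (2S)-2-[(triisopropylsilyl)oxy]but-3-yn-1-yl 2,2-dimethylpropanoate
Conditions: TIPSOTf, 2,6-lutidine, CH2Cl2, 0 °C to rt
Reagents that add atoms: triisopropylsilyl trifluoromethanesulfonate, CC(C)[Si](OS(=O)(=O)C(F)(F)F)(C(C)C)C(C)C
Why: Silyl triflate silylation of the hindered secondary alcohol. The triisopropylsilyl group is the lasting C4 protecting group: it resists migration to the neighbouring oxygen under base, does not coordinate the hydrogenation catalyst and shields one face of the later enol ether.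

Step 5
Reactants: 5 (2S)-2-[(triisopropylsilyl)oxy]but-3-yn-1-yl 2,2-dimethylpropanoate; 6 4-(benzyloxy)-3-methoxybenzaldehyde
Product: 8 (2S,5R)-5-[4-(benzyloxy)-3-methoxyphenyl]-5-hydroxy-2-[(triisopropylsilyl)oxy]pent-3-yn-1-yl 2,2-dimethylpropanoate, via ethylzinc acetylide 7 (not isolated)
Conditions: Et2Zn, Cy2NH (5 mol%), Et2O, rt; then (S)-BINOL (20 mol%), Ti(Oi-Pr)4 (50 mol%), 6, rt; aq. NH4Cl
Reagents that add atoms: diethylzinc, CC[Zn]CC (zinc and one ethyl group are present only in intermediate 7; no atoms remain in 8)
Why: Catalytic asymmetric addition of an alkynylzinc reagent to an aromatic aldehyde under titanium–BINOLate control, a reaction type well established for aryl aldehydes; the C4 centre is insulated by the linear alkyne, so C1' is set by the catalyst alone. (S)-BINOL is expected to send the alkynyl group to the Si face of 6, the sense it shows in the related dialkylzinc additions, which gives the 5R carbinol (alkynyl outranks aryl); the configuration of 8 would be verified by Mosher ester analysis, and (R)-BINOL would be used should the sense prove opposite. Direct alkynylation is preferred to oxidation and reduction through the aryl alkynyl ketone, whose two π-substituents are poorly distinguished by transfer-hydrogenation catalysts.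

Step 6
Reactants: 8 (2S,5R)-5-[4-(benzyloxy)-3-methoxyphenyl]-5-hydroxy-2-[(triisopropylsilyl)oxy]pent-3-yn-1-yl 2,2-dimethylpropanoate
Product: 9 (2S,5R)-5-[4-(benzyloxy)-3-methoxyphenyl]-5-[(triethylsilyl)oxy]-2-[(triisopropylsilyl)oxy]pent-3-yn-1-yl 2,2-dimethylpropanoate
Conditions: TESCl, imidazole, CH2Cl2, 0 °C
Reagents that add atoms: chlorotriethylsilane, CC[Si](Cl)(CC)CC
Why: Standard silylation of a secondary alcohol. Triethylsilyl is bulky enough to keep the propargylic oxygen from binding palladium in the key step, yet is cleaved by fluoride far faster than the C4 triisopropylsilyl ether, which allows the C1' hydroxyl to be freed selectively later.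

Step 7
Reactants: 9 (2S,5R)-5-[4-(benzyloxy)-3-methoxyphenyl]-5-[(triethylsilyl)oxy]-2-[(triisopropylsilyl)oxy]pent-3-yn-1-yl 2,2-dimethylpropanoate
Product: 10 (2S,5R)-5-[4-(benzyloxy)-3-methoxyphenyl]-5-[(triethylsilyl)oxy]-2-[(triisopropylsilyl)oxy]pent-3-yn-1-ol
Conditions: i-Bu2AlH (2.5 equiv), CH2Cl2, −78 °C; aq. potassium sodium tartrate
Reagents that add atoms: none
Why: Reductive cleavage of the pivalate ester by the aluminium hydride at low temperature; silyl ethers, the benzyl ether and the alkyne are inert under these conditions. Reduction is used instead of methanolysis to avoid alkoxide-induced silyl migration or loss of the triethylsilyl group.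

Step 8
Reactants: 11 4-iodo-2-methoxyphenol
Product: 12 1-(benzyloxy)-4-iodo-2-methoxybenzene
Conditions: BnBr, K2CO3, DMF, rt
Reagents that add atoms: benzyl bromide, BrCc1ccccc1
Why: Williamson etherification of the phenol. The benzyl ether is stable to carbonate with palladium, to fluoride and to the iridium hydrogenation, and is removed only in the last step.

Step 9
Reactants: 10 (2S,5R)-5-[4-(benzyloxy)-3-methoxyphenyl]-5-[(triethylsilyl)oxy]-2-[(triisopropylsilyl)oxy]pent-3-yn-1-ol; 12 1-(benzyloxy)-4-iodo-2-methoxybenzene
Product: 13 (4S)-3-[4-(benzyloxy)-3-methoxyphenyl]-2-{(R)-[4-(benzyloxy)-3-methoxyphenyl][(triethylsilyl)oxy]methyl}-4-[(triisopropylsilyl)oxy]-4,5-dihydrofuran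
Conditions: Pd(PPh3)4 (10 mol%), 12 (1.5 equiv), K2CO3 (3 equiv), anhydrous MeCN, 65 °C; chromatography on Et3N-deactivated silica
Reagents that add atoms: none
Why: Proposed new method: oxidative addition of 12 to zerovalent palladium gives ArPdI(PPh3)2 (divalent palladium), which binds the C2≡C3 alkyne of 10; the C5 hydroxyl then attacks C2 on the face opposite the metal (anti-oxypalladation), carbonate takes up the proton, and reductive elimination from the C3 vinyl(aryl)palladium species forms the C3–ring A bond and returns zerovalent palladium. The closest known reaction type is the palladium-catalysed arylative cyclisation of 2-alkynylphenols with aryl halides to 2,3-disubstituted benzofurans; closure of an aliphatic 3-alkyn-1-ol in the same sense under electrophilic activation is known from iodocyclisations, but the aryl-transfer version on such an alcohol is not. The one ring formed, the dihydrofuran, closes in the 5-endo-dig mode. No stereocentre is created: C2 and C3 become a planar enol ether, and C4 and C1' are not touched. The step needs regioselectivity (oxygen to C2, aryl to C3), which the tether secures because attack at C3 would give an oxetane and the C1' oxygen is silylated. It also needs oxypalladation to outrun intermolecular syn-carbopalladation, alcohol oxidation by the arylpalladium species and silyl migration; the two bulky silyloxy-bearing propargylic carbons, the protected C1' oxygen, the mild carbonate base and the migration-resistant triisopropylsilyl group are meant to secure this. The product is an acid-labile enol ether with an allylic C4 silyloxy group, so it is handled on base-washed silica to prevent loss of silanol and aromatisation to a furan.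

Step 10
Reactants: 13 (4S)-3-[4-(benzyloxy)-3-methoxyphenyl]-2-{(R)-[4-(benzyloxy)-3-methoxyphenyl][(triethylsilyl)oxy]methyl}-4-[(triisopropylsilyl)oxy]-4,5-dihydrofuran
Product: 14 (R)-[4-(benzyloxy)-3-methoxyphenyl]{(4S)-3-[4-(benzyloxy)-3-methoxyphenyl]-4-[(triisopropylsilyl)oxy]-4,5-dihydrofuran-2-yl}methanol
Conditions: Bu4NF (1.1 equiv), THF, −20 to 0 °C; aq. NH4Cl
Reagents that add atoms: none
Why: Fluoride cleaves the triethylsilyl ether far faster than the hindered triisopropylsilyl ether, so one equivalent at low temperature frees only the C1' hydroxyl, and the basic medium is safe for the enol ether. The free hydroxyl is the directing group of the next step.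

Step 11
Reactants: 14 (R)-[4-(benzyloxy)-3-methoxyphenyl]{(4S)-3-[4-(benzyloxy)-3-methoxyphenyl]-4-[(triisopropylsilyl)oxy]-4,5-dihydrofuran-2-yl}methanol
Product: 15 (R)-[4-(benzyloxy)-3-methoxyphenyl]{(2S,3S,4S)-3-[4-(benzyloxy)-3-methoxyphenyl]-4-[(triisopropylsilyl)oxy]oxolan-2-yl}methanol
Conditions: [Ir(cod)(PCy3)(py)]PF6 (10 mol%, two portions), H2 (1 atm), CH2Cl2, rt
Reagents that add atoms: none
Why: Hydroxyl-directed homogeneous hydrogenation with the cationic iridium complex (monovalent iridium), the catalyst class that reduces tetrasubstituted alkenes when a neighbouring hydroxyl binds the metal. In the rotamer that relieves allylic 1,3-strain between C1' and ring A (C1'–H in the alkene plane), the R-configured C1' hydroxyl lies on the face opposite the C4 silyl ether, so both hydrogens are delivered to C2 and C3 from that face, which is also the less hindered one because the other is covered by the silyl ether and ring B. C2 and C3 are thus set together, with ring A and the carbinol side chain cis to the C4 oxygen; the 3S descriptor of 15 reflects the priority of silicon, not a different configuration from the target.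

Step 12
Reactants: 15 (R)-[4-(benzyloxy)-3-methoxyphenyl]{(2S,3S,4S)-3-[4-(benzyloxy)-3-methoxyphenyl]-4-[(triisopropylsilyl)oxy]oxolan-2-yl}methanol
Product: 16 (2S,3R,4S)-3-[4-(benzyloxy)-3-methoxyphenyl]-2-{(R)-[4-(benzyloxy)-3-methoxyphenyl](hydroxy)methyl}oxolan-4-ol
Conditions: Bu4NF (2 equiv), THF, rt; aq. NH4Cl
Reagents that add atoms: none
Why: Fluoride-mediated cleavage of the secondary triisopropylsilyl ether; the saturated oxolane, the benzyl ethers and the benzylic alcohol are inert to fluoride.

Step 13
Reactants: 16 (2S,3R,4S)-3-[4-(benzyloxy)-3-methoxyphenyl]-2-{(R)-[4-(benzyloxy)-3-methoxyphenyl](hydroxy)methyl}oxolan-4-ol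
Product: 17 target
Conditions: H2 (1 atm), 10% Pd/C, EtOAc, rt; stopped when debenzylation is complete
Reagents that add atoms: none
Why: Hydrogenolysis of the two aryl benzyl ethers over palladium in a neutral aprotic solvent. Aryl benzyl ethers cleave much faster than the secondary benzylic C1'–O bond, and no stereocentre is affected.

## Compound list

1 | (R)-2,2-dimethyl-1,3-dioxolane-4-carbaldehyde (D-glyceraldehyde acetonide) | CC1(C)OC[C@@H](O1)C=O | starting material
2 | (S)-4-ethynyl-2,2-dimethyl-1,3-dioxolane | CC1(C)OC[C@@H](O1)C#C | intermediate
3 | (S)-but-3-yne-1,2-diol | OC[C@@H](O)C#C | intermediate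
4 | (2S)-2-hydroxybut-3-yn-1-yl 2,2-dimethylpropanoate | CC(C)(C)C(=O)OC[C@@H](O)C#C | intermediate
5 | (2S)-2-[(triisopropylsilyl)oxy]but-3-yn-1-yl 2,2-dimethylpropanoate | CC(C)(C)C(=O)OC[C@@H](O[Si](C(C)C)(C(C)C)C(C)C)C#C | intermediate
6 | 4-(benzyloxy)-3-methoxybenzaldehyde | COc1cc(C=O)ccc1OCc1ccccc1 | starting material
7 | ethyl[(3S)-4-(pivaloyloxy)-3-[(triisopropylsilyl)oxy]but-1-yn-1-yl]zinc (ethylzinc acetylide, not isolated) | CC(C)(C)C(=O)OC[C@@H](O[Si](C(C)C)(C(C)C)C(C)C)C#C[Zn]CC | intermediate
8 | (2S,5R)-5-[4-(benzyloxy)-3-methoxyphenyl]-5-hydroxy-2-[(triisopropylsilyl)oxy]pent-3-yn-1-yl 2,2-dimethylpropanoate | CC(C)(C)C(=O)OC[C@@H](O[Si](C(C)C)(C(C)C)C(C)C)C#C[C@H](O)c1ccc(OCc2ccccc2)c(OC)c1 | intermediate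
9 | (2S,5R)-5-[4-(benzyloxy)-3-methoxyphenyl]-5-[(triethylsilyl)oxy]-2-[(triisopropylsilyl)oxy]pent-3-yn-1-yl 2,2-dimethylpropanoate | CC(C)(C)C(=O)OC[C@@H](O[Si](C(C)C)(C(C)C)C(C)C)C#C[C@H](O[Si](CC)(CC)CC)c1ccc(OCc2ccccc2)c(OC)c1 | intermediate
10 | (2S,5R)-5-[4-(benzyloxy)-3-methoxyphenyl]-5-[(triethylsilyl)oxy]-2-[(triisopropylsilyl)oxy]pent-3-yn-1-ol (key-step precursor; chain C1 = ring C5, C2 = ring C4, C5 = C1') | OC[C@@H](O[Si](C(C)C)(C(C)C)C(C)C)C#C[C@H](O[Si](CC)(CC)CC)c1ccc(OCc2ccccc2)c(OC)c1 | intermediate
11 | 4-iodo-2-methoxyphenol | COc1cc(I)ccc1O | starting material
12 | 1-(benzyloxy)-4-iodo-2-methoxybenzene | COc1cc(I)ccc1OCc1ccccc1 | intermediate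
13 | (4S)-3-[4-(benzyloxy)-3-methoxyphenyl]-2-{(R)-[4-(benzyloxy)-3-methoxyphenyl][(triethylsilyl)oxy]methyl}-4-[(triisopropylsilyl)oxy]-4,5-dihydrofuran (key-step product) | COc1cc(C2=C([C@H](O[Si](CC)(CC)CC)c3ccc(OCc4ccccc4)c(OC)c3)OC[C@H]2O[Si](C(C)C)(C(C)C)C(C)C)ccc1OCc1ccccc1 | intermediate
14 | (R)-[4-(benzyloxy)-3-methoxyphenyl]{(4S)-3-[4-(benzyloxy)-3-methoxyphenyl]-4-[(triisopropylsilyl)oxy]-4,5-dihydrofuran-2-yl}methanol | COc1cc(C2=C([C@H](O)c3ccc(OCc4ccccc4)c(OC)c3)OC[C@H]2O[Si](C(C)C)(C(C)C)C(C)C)ccc1OCc1ccccc1 | intermediate
15 | (R)-[4-(benzyloxy)-3-methoxyphenyl]{(2S,3S,4S)-3-[4-(benzyloxy)-3-methoxyphenyl]-4-[(triisopropylsilyl)oxy]oxolan-2-yl}methanol (all-cis ring) | COc1cc([C@H]2[C@@H]([C@H](O)c3ccc(OCc4ccccc4)c(OC)c3)OC[C@H]2O[Si](C(C)C)(C(C)C)C(C)C)ccc1OCc1ccccc1 | intermediate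
16 | (2S,3R,4S)-3-[4-(benzyloxy)-3-methoxyphenyl]-2-{(R)-[4-(benzyloxy)-3-methoxyphenyl](hydroxy)methyl}oxolan-4-ol (all-cis ring) | COc1cc([C@H]2[C@@H]([C@H](O)c3ccc(OCc4ccccc4)c(OC)c3)OC[C@H]2O)ccc1OCc1ccccc1 | intermediate
17 | (2S,3R,4S)-3-(4-hydroxy-3-methoxyphenyl)-2-[(R)-hydroxy(4-hydroxy-3-methoxyphenyl)methyl]oxolan-4-ol | COc1cc([C@H]2[C@@H]([C@H](O)c3ccc(O)c(OC)c3)OC[C@H]2O)ccc1O | target

## Step count and least certain steps

Total: 13 steps. Longest linear sequence: 12 steps (steps 1–7, then 9–13); step 8 is a one-step side branch.

**Step 9 (key step, proposed new method).**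
- What may go wrong: the neutral aliphatic hydroxyl may attack the palladium-bound alkyne too slowly, so that intermolecular syn-carbopalladation, reduction of the aryl iodide or protodepalladation to the non-arylated dihydrofuran take over. Loss of silanol from C4 with aromatisation may also consume the product on the metal or on silica.
- Fallback (known chemistry, from 10 back to 13): 5-endo-dig iodocyclisation of 10 with I2 and NaHCO3 in MeCN at 0 °C gives the 3-iodo-4,5-dihydrofuran F1. Suzuki–Miyaura coupling of F1 with commercial [4-(benzyloxy)-3-methoxyphenyl]boronic acid (COc1cc(B(O)O)ccc1OCc1ccccc1), PdCl2(dppf) and aqueous K3PO4 in THF at 50 °C then forms the C3–ring A bond and gives 13. Oxygen and aryl are added in two separate, established operations instead of one.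

**Step 11 (directed hydrogenation).**
- What may go wrong: the tetrasubstituted, doubly flanked enol ether may not turn over, or face selection may be incomplete if the reactive rotamer differs from the one assumed. Acid derived from the catalyst may ionise the doubly activated C1' alcohol or cause loss of the C4 silanol. The allylic alcohol 14 may also prove too labile to isolate after step 10.
- Fallback (from 13 back to 16): the bis-silyl ether 13 is hydrogenated heterogeneously (5% Pt/C, H2 at 5 bar, EtOAc with a trace of Et3N). This relies on syn delivery from the catalyst surface and on steric approach control instead of hydroxyl direction: the C4 triisopropylsilyl ether and ring B cover one face, and the C1' triethylsilyloxy group on the other face is the smaller obstacle. It gives the bis-silylated all-cis oxolane F2. Excess Bu4NF in THF removes both silyl groups from F2 and gives 16. This path avoids 14 altogether.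

**Step 5 (asymmetric alkynylation).**
- What may go wrong: insufficient or inverted facial selectivity at C1', or competing ethyl transfer to the aldehyde, because the alkyne carries a bulky propargylic silyl ether and an ester.
- Fallback (from 5 back to 8): 5 is deprotonated with LiN(SiMe3)2 in THF at −78 °C and added to 6 without stereocontrol, giving the C1' epimer mixture F3. MnO2 in CH2Cl2 oxidises F3 to the ynone F4. F4 is reduced with the enantiomer of B-isopinocampheyl-9-borabicyclo[3.3.1]nonane (Alpine-Borane) that gives the 5R carbinol 8; this reagent treats the rod-like alkynyl group as the small substituent and the aryl group as the large one.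

**Step 13 (hydrogenolysis).**
- What may go wrong: over-reduction by hydrogenolysis of the benzylic C1'–O bond once the para phenol is free, or slow debenzylation that invites it.
- Fallback (from 15 to 17): the benzyl groups of 15 are transferred to silane with Pd(OAc)2, Et3SiH and Et3N in CH2Cl2 at rt, giving the bis(aryl triethylsilyl ether) F5. Any C1' oxygen silylated under these conditions converges in the next operation. Bu4NF in THF then removes the aryl silyl groups and the C4 triisopropylsilyl group together and gives 17 without exposing the benzylic alcohol to hydrogen on palladium.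

## Further compounds

F1 | step 9 | (4R)-2-{(R)-[4-(benzyloxy)-3-methoxyphenyl][(triethylsilyl)oxy]methyl}-3-iodo-4-[(triisopropylsilyl)oxy]-4,5-dihydrofuran (same spatial arrangement at C4 as in 13; the descriptor changes because iodine raises the priority of C3) | IC1=C([C@H](O[Si](CC)(CC)CC)c2ccc(OCc3ccccc3)c(OC)c2)OC[C@H]1O[Si](C(C)C)(C(C)C)C(C)C
F2 | step 11 | {(R)-[4-(benzyloxy)-3-methoxyphenyl]{(2S,3S,4S)-3-[4-(benzyloxy)-3-methoxyphenyl]-4-[(triisopropylsilyl)oxy]oxolan-2-yl}methoxy}triethylsilane (all-cis ring) | COc1cc([C@H]2[C@@H]([C@H](O[Si](CC)(CC)CC)c3ccc(OCc4ccccc4)c(OC)c3)OC[C@H]2O[Si](C(C)C)(C(C)C)C(C)C)ccc1OCc1ccccc1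
F3 | step 5 | (2S,5RS)-5-[4-(benzyloxy)-3-methoxyphenyl]-5-hydroxy-2-[(triisopropylsilyl)oxy]pent-3-yn-1-yl 2,2-dimethylpropanoate (mixture of 8 and its C5 epimer) | CC(C)(C)C(=O)OC[C@@H](O[Si](C(C)C)(C(C)C)C(C)C)C#CC(O)c1ccc(OCc2ccccc2)c(OC)c1
F4 | step 5 | (2S)-5-[4-(benzyloxy)-3-methoxyphenyl]-5-oxo-2-[(triisopropylsilyl)oxy]pent-3-yn-1-yl 2,2-dimethylpropanoate | CC(C)(C)C(=O)OC[C@@H](O[Si](C(C)C)(C(C)C)C(C)C)C#CC(=O)c1ccc(OCc2ccccc2)c(OC)c1
F5 | step 13 | (R)-{3-methoxy-4-[(triethylsilyl)oxy]phenyl}{(2S,3S,4S)-3-{3-methoxy-4-[(triethylsilyl)oxy]phenyl}-4-[(triisopropylsilyl)oxy]oxolan-2-yl}methanol | COc1cc([C@H]2[C@@H]([C@H](O)c3ccc(O[Si](CC)(CC)CC)c(OC)c3)OC[C@H]2O[Si](C(C)C)(C(C)C)C(C)C)ccc1O[Si](CC)(CC)CC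
A1 | alternative 1 | (2R)-2-[4-(benzyloxy)-3-methoxyphenyl]-6-hydroxy-2H-pyran-3(6H)-one (anomeric mixture) | O=C1C=CC(O)O[C@@H]1c1ccc(OCc2ccccc2)c(OC)c1
A2 | alternative 1 | (R)-[4-(benzyloxy)-3-methoxyphenyl](furan-2-yl)methanol | O[C@@H](c1ccco1)c1ccc(OCc2ccccc2)c(OC)c1
A3 | alternative 2 | conjunctive coupling product: acyclic C1'–C5 chain with ring A on C3, pinacol boronate on C4, (isopropoxydimethylsilyl)methyl as C5, 4-methoxybenzyl ether at C2 and tert-butyldimethylsilyl ether at C1' | COc1cc([C@@H]([C@H](OCc2ccc(OC)cc2)[C@H](O[Si](C)(C)C(C)(C)C)c2ccc(OCc3ccccc3)c(OC)c2)[C@H](B2OC(C)(C)C(C)(C)O2)C[Si](C)(C)OC(C)C)ccc1OCc1ccccc1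
A4 | alternative 2 | 2-[(1Z,3S,4R)-4-[4-(benzyloxy)-3-methoxyphenyl]-4-[(tert-butyldimethylsilyl)oxy]-3-[(4-methoxybenzyl)oxy]but-1-en-1-yl]-4,4,5,5-tetramethyl-1,3,2-dioxaborolane | CC1(C)OB(/C=C\[C@H](OCc2ccc(OC)cc2)[C@H](O[Si](C)(C)C(C)(C)C)c2ccc(OCc3ccccc3)c(OC)c2)OC1(C)C
A5 | alternative 2 | 4-(benzyloxy)-3-methoxyphenyl trifluoromethanesulfonate | COc1cc(OS(=O)(=O)C(F)(F)F)ccc1OCc1ccccc1
A6 | alternative 2 | chloro{[dimethyl(propan-2-yloxy)silyl]methyl}magnesium | CC(C)O[Si](C)(C)C[Mg]Cl
A7 | alternative 3 | 2,3-cis-3,4-trans 4-[dimethyl(phenyl)silyl]oxolane with ring A (as pivalate) on C3 and the tert-butyldimethylsilyl-protected (R)-carbinol bearing ring B (as benzyl ether) on C2 | COc1cc([C@H]2[C@@H]([C@H](O[Si](C)(C)C(C)(C)C)c3ccc(OCc4ccccc4)c(OC)c3)OC[C@@H]2[Si](C)(C)c3ccccc3)ccc1OC(=O)C(C)(C)C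
A8 | alternative 3 | (R)-2-[4-(benzyloxy)-3-methoxyphenyl]-2-[(tert-butyldimethylsilyl)oxy]acetaldehyde | O=C[C@H](O[Si](C)(C)C(C)(C)C)c1ccc(OCc2ccccc2)c(OC)c1
A9 | alternative 3 | 4-{(1E)-3-[dimethyl(phenyl)silyl]prop-1-en-1-yl}-2-methoxyphenyl 2,2-dimethylpropanoate | COc1cc(/C=C/C[Si](C)(C)c2ccccc2)ccc1OC(=O)C(C)(C)C
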